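The benzene ring of the dihydroisocoumarin (ring C) is hexasubstituted, and its two oxygens, on C8' and C6', stand meta to each other with the C7' methyl group between them. A ketene carbonyl carbon and a siloxyalkyne deliver exactly this array, so ring C is cut into a vinylketene and 1-(triisopropylsiloxy)propyne. One light-then-heat operation (Wolff rearrangement, [2+2] cycloaddition, 4π opening, 6π closure) forges C7'–C8', C5'–C6' and C8'–C8a' and brings in five of the six ring C substituents. Its precursor is α-diazo enone 16: the diazo carbon bears C9 and the 5-O-benzyl chromone, the alkene bears the silylated (R)-2-hydroxypropyl chain. C1' follows by phenol-directed formylation at C8a'.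

Key step: step 12

Remark: locants without primes are chromone locants (ring A pyranone, ring B benzene), primed locants are 3,4-dihydroisocoumarin locants (ring C benzene, ring D lactone), and C9 is the bridging CH2.
Remark: the alkyne partner needs a methyl group on its nucleophilic carbon, so its ynolate is made by oxygen transfer to 1-propynyllithium, taken as commercial; a one-carbon ester homologation would have to start from an acetate.

Step 1
Reactants: 1 1-(2,6-dihydroxy-4-methoxyphenyl)ethan-1-one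
Product: 3 5-hydroxy-7-methoxy-2-methyl-4H-chromen-4-one (eugenin), via β-diketone 2 (not isolated)
Conditions: NaH, EtOAc, THF, 0 → 65 °C; then conc. HCl, AcOH, 80 °C
Reagents that add atoms: ethyl acetate, CCOC(C)=O
Why: Claisen condensation of the methyl ketone enolate with ethyl acetate gives the β-diketone, and acid-catalysed cyclodehydration onto either of the two equivalent phenols (classical 2-methylchromone synthesis) leaves the other one as the chelated 5-OH.

Step 2
Reactants: 3 5-hydroxy-7-methoxy-2-methyl-4H-chromen-4-one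
Product: 4 7-methoxy-2-methyl-5-(prop-2-en-1-yloxy)-4H-chromen-4-one
Conditions: allyl bromide, K2CO3, DMF, 60 °C
Reagents that add atoms: allyl bromide, C=CCBr
Why: Williamson etherification, in which the chelated 5-OH is the only acidic site and is alkylated by the reactive allylic bromide in warm DMF.

Step 3
Reactants: 4 7-methoxy-2-methyl-5-(prop-2-en-1-yloxy)-4H-chromen-4-one
Product: 5 5-hydroxy-7-methoxy-2-methyl-6-(prop-2-en-1-yl)-4H-chromen-4-one
Conditions: PhNEt2, 200 °C
Reagents that add atoms: none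
Why: Aromatic Claisen rearrangement ([3,3]-sigmatropic shift), in which C6 is the only free ortho carbon of the aryl allyl ether (the other ortho atom is the ring-fusion carbon C4a) and tautomerization of the C6 dienone restores the chelated phenol.

Step 4
Reactants: 5 5-hydroxy-7-methoxy-2-methyl-6-(prop-2-en-1-yl)-4H-chromen-4-one
Product: 6 5-(benzyloxy)-7-methoxy-2-methyl-6-(prop-2-en-1-yl)-4H-chromen-4-one
Conditions: BnBr, Cs2CO3, Bu4NI (cat.), DMF, 60 °C
Reagents that add atoms: benzyl bromide, BrCc1ccccc1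
Why: Williamson benzylation of the hindered chelated phenol through its caesium phenoxide, which masks O5 so that it cannot trap the ketene of step 12.

Step 5
Reactants: 6 5-(benzyloxy)-7-methoxy-2-methyl-6-(prop-2-en-1-yl)-4H-chromen-4-one
Product: 8 5-(benzyloxy)-6-(3-hydroxypropyl)-7-methoxy-2-methyl-4H-chromen-4-one, via B-alkyl-9-BBN adduct 7 (not isolated)
Conditions: 9-BBN, THF, 0 → 20 °C; then NaBO3·4H2O, H2O, 20 °C
Reagents that add atoms: sodium perborate, [Na+].[O-]OB=O
Why: Anti-Markovnikov hydroboration of the terminal alkene by 9-BBN is much faster than reduction of the vinylogous-ester carbonyl, and the mild perborate oxidation of the C–B bond spares the base-sensitive pyranone.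

Step 6
Reactants: 8 5-(benzyloxy)-6-(3-hydroxypropyl)-7-methoxy-2-methyl-4H-chromen-4-one
Product: 9 3-[5-(benzyloxy)-7-methoxy-2-methyl-4-oxo-4H-chromen-6-yl]propanoic acid
Conditions: TEMPO (cat.), PhI(OAc)2, MeCN/H2O, 20 °C
Reagents that add atoms: water, O
Why: TEMPO-catalysed oxidation with PhI(OAc)2 in aqueous acetonitrile takes the primary alcohol through the aldehyde hydrate to the carboxylic acid without touching the chromone or the benzyl ether.

Step 7
Reactants: 10 (2R)-pent-4-yn-2-ol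
Product: 11 tert-butyldimethyl[(2R)-pent-4-yn-2-yloxy]silane
Conditions: TBSCl, imidazole, DMF, 20 °C
Reagents that add atoms: tert-butyldimethylsilyl chloride, CC(C)(C)[Si](C)(C)Cl
Why: Standard silylation of a secondary alcohol, in which the C–O bond is not involved, so the (R) configuration is retained.

Step 8
Reactants: 11 tert-butyldimethyl[(2R)-pent-4-yn-2-yloxy]silane
Product: 12 tert-butyldimethyl{[(2R)-4-(tributylstannyl)pent-4-en-2-yl]oxy}silane
Conditions: Bu3Sn–SiMe3, H2O, Cu(OAc)2 (cat.), P(t-Bu)3 (cat.), THF, 20 °C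
Reagents that add atoms: tributyl(trimethylsilyl)stannane, CCCC[Sn](CCCC)(CCCC)[Si](C)(C)C
Why: Copper-catalysed α-selective hydrostannylation, in which syn-stannylcupration of the terminal alkyne places tin on the internal carbon and copper on the terminal one and protonolysis by water releases the branched 2-stannylalkene.

Step 9
Reactants: 9 3-[5-(benzyloxy)-7-methoxy-2-methyl-4-oxo-4H-chromen-6-yl]propanoic acid; 12 tert-butyldimethyl{[(2R)-4-(tributylstannyl)pent-4-en-2-yl]oxy}silane
Product: 14 5-(benzyloxy)-6-[(6R)-6-(tert-butyldimethylsilyloxy)-4-methylidene-3-oxoheptyl]-7-methoxy-2-methyl-4H-chromen-4-one, via acid chloride 13 (not isolated)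
Conditions: (COCl)2, DMF (cat.), CH2Cl2, 0 → 20 °C, evaporate; then 12, PdCl2(PPh3)2 (cat.), toluene, 70 °C
Reagents that add atoms: none
Why: Stille acylation, in which the acid chloride adds oxidatively to zerovalent palladium, the alkenyl group is transferred from tin and reductive elimination gives the α-methylene ketone under neutral conditions that tolerate chromone, benzyl ether and silyl ether.

Step 10
Reactants: 14 5-(benzyloxy)-6-[(6R)-6-(tert-butyldimethylsilyloxy)-4-methylidene-3-oxoheptyl]-7-methoxy-2-methyl-4H-chromen-4-one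
Product: 16 5-(benzyloxy)-6-[(6R)-6-(tert-butyldimethylsilyloxy)-2-diazo-4-methylidene-3-oxoheptyl]-7-methoxy-2-methyl-4H-chromen-4-one, via trifluoroacetyl ketone 15 (not isolated)
Conditions: LiN(SiMe3)2, THF, −78 °C; CF3CO2CH2CF3, −78 °C; 1 M HCl work-up; then MsN3, Et3N, H2O, MeCN, 20 °C
Reagents that add atoms: methanesulfonyl azide, CS(=O)(=O)N=[N+]=[N-]
Why: Detrifluoroacetylative diazo transfer, in which kinetic deprotonation at −78 °C occurs at the only α-CH2 of the enone (the future C5', faster than at the vinylogous 2-methyl group of ring A), the enolate is trifluoroacetylated and the activated 1,3-dicarbonyl compound takes the diazo group from mesyl azide with loss of the trifluoroacetyl group.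

Step 11
Reactants: 17 prop-1-yn-1-yllithium
Product: 19 triisopropyl(prop-1-yn-1-yloxy)silane [1-(triisopropylsiloxy)propyne], via lithium propynolate 18 (not isolated)
Conditions: t-BuOOH, LiN(SiMe3)2, THF, −78 → 0 °C; then i-Pr3SiOTf, −78 → 0 °C
Reagents that add atoms: tert-butyl hydroperoxide, CC(C)(C)OO; triisopropylsilyl trifluoromethanesulfonate, CC(C)[Si](OS(=O)(=O)C(F)(F)F)(C(C)C)C(C)C
Why: Oxidation of the lithium acetylide by lithium tert-butylperoxide (oxygen transfer with loss of tert-butoxide) gives the lithium ynolate, which the bulky silyl triflate silylates on oxygen and not on carbon.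

Step 12
Reactants: 16 5-(benzyloxy)-6-[(6R)-6-(tert-butyldimethylsilyloxy)-2-diazo-4-methylidene-3-oxoheptyl]-7-methoxy-2-methyl-4H-chromen-4-one; 19 triisopropyl(prop-1-yn-1-yloxy)silane
Product: 23 5-(benzyloxy)-6-({6-[(2R)-2-(tert-butyldimethylsilyloxy)propyl]-4-hydroxy-3-methyl-2-(triisopropylsilyloxy)phenyl}methyl)-7-methoxy-2-methyl-4H-chromen-4-one, via vinylketene 20 (not isolated), via vinylcyclobutenone 21 (not isolated), via dienylketene 22 (not isolated)
Conditions: 19 (excess), degassed ClCH2CH2Cl, 450 nm LEDs, 20 °C; then 80 °C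
Reagents that add atoms: none
Why: Light of 450 nm is absorbed only by the conjugated diazo ketone of 16 (the 5-alkoxychromone of rings A and B absorbs in the ultraviolet), N2 leaves with 1,2-shift of the alkenyl group (photochemical Wolff rearrangement) and vinylketene 20 results; the electron-rich methyl-bearing carbon of 19 attacks the ketene carbonyl carbon and the siloxy-bearing carbon bonds to the ketene α-carbon, a [2+2] cycloaddition that sets C7'–C8' and C5'–C6' in vinylcyclobutenone 21. Ring strain then drives thermal conrotatory 4π opening of the C8'–C5' bond to dienylketene 22, and ring C is closed by thermal disrotatory 6π electrocyclization between C8' and C8a', after which tautomerization of the cyclohexadienone gives the phenol. The closest known reaction type is the Danheiser benzannulation of photochemically generated vinylketenes with siloxyalkynes. No stereocentre is created, and the (R)-carbinol centre is remote from every reacting atom and keeps its configuration. The step needs regiocontrol in the [2+2] event, secured by the oxygen-polarized triple bond of 19 (methyl at C7' between the two oxygens, C9 at C5'), and clean intermolecular ketene capture, secured by the benzyl ether on O5, which removes the only nucleophile that could reach the ketene intramolecularly. It also needs the Wolff shift to outrun 1,2-hydrogen migration from C9, which direct excitation of the s-cis diazo ketone favours.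

Step 13
Reactants: 23 5-(benzyloxy)-6-({6-[(2R)-2-(tert-butyldimethylsilyloxy)propyl]-4-hydroxy-3-methyl-2-(triisopropylsilyloxy)phenyl}methyl)-7-methoxy-2-methyl-4H-chromen-4-one
Product: 24 3-{[5-(benzyloxy)-7-methoxy-2-methyl-4-oxo-4H-chromen-6-yl]methyl}-2-[(2R)-2-(tert-butyldimethylsilyloxy)propyl]-6-hydroxy-5-methyl-4-(triisopropylsilyloxy)benzaldehyde
Conditions: MgCl2, Et3N, (CH2O)n, MeCN, 80 °C
Reagents that add atoms: paraformaldehyde (as formaldehyde), C=O
Why: Magnesium-mediated ortho-formylation (Casnati–Skattebøl reaction), in which the magnesium phenoxide of the C8' hydroxyl delivers formaldehyde to the only free ortho carbon, C8a', and the hydroxymethyl intermediate is oxidized to the aldehyde by hydride transfer to a second formaldehyde.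

Step 14
Reactants: 24 3-{[5-(benzyloxy)-7-methoxy-2-methyl-4-oxo-4H-chromen-6-yl]methyl}-2-[(2R)-2-(tert-butyldimethylsilyloxy)propyl]-6-hydroxy-5-methyl-4-(triisopropylsilyloxy)benzaldehyde
Product: 25 3-{[5-(benzyloxy)-7-methoxy-2-methyl-4-oxo-4H-chromen-6-yl]methyl}-2-[(2R)-2-(tert-butyldimethylsilyloxy)propyl]-6-hydroxy-5-methyl-4-(triisopropylsilyloxy)benzoic acid
Conditions: NaClO2, NaH2PO4, 2-methylbut-2-ene, t-BuOH/THF/H2O, 0 → 20 °C
Reagents that add atoms: sodium chlorite, [Na+].[O-]Cl=O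
Why: Pinnick oxidation converts the hindered salicylaldehyde into the salicylic acid, ring C has no free position left for chlorination and 2-methylbut-2-ene removes the hypochlorous acid.

Step 15
Reactants: 25 3-{[5-(benzyloxy)-7-methoxy-2-methyl-4-oxo-4H-chromen-6-yl]methyl}-2-[(2R)-2-(tert-butyldimethylsilyloxy)propyl]-6-hydroxy-5-methyl-4-(triisopropylsilyloxy)benzoic acid
Product: 27 (3R)-5-{[5-(benzyloxy)-7-methoxy-2-methyl-4-oxo-4H-chromen-6-yl]methyl}-6,8-dihydroxy-3,7-dimethyl-3,4-dihydro-1H-isochromen-1-one, via hydroxy acid 26 (not isolated)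
Conditions: Bu4NF, THF, 20 → 40 °C; then 2 M HCl, 20 → 40 °C
Reagents that add atoms: none
Why: Fluoride cleaves both the aryl triisopropylsilyl ether and the secondary tert-butyldimethylsilyl ether, and on acidification the δ-hydroxy acid closes ring D by acid-catalysed lactonization at the acyl carbon, which leaves the configuration at C3' untouched.

Step 16
Reactants: 27 (3R)-5-{[5-(benzyloxy)-7-methoxy-2-methyl-4-oxo-4H-chromen-6-yl]methyl}-6,8-dihydroxy-3,7-dimethyl-3,4-dihydro-1H-isochromen-1-one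
Product: 28 (3R)-6,8-dihydroxy-5-[(5-hydroxy-7-methoxy-2-methyl-4-oxo-4H-chromen-6-yl)methyl]-3,7-dimethyl-3,4-dihydro-1H-isochromen-1-one (CNP0180307.1)
Conditions: H2 (1 atm), Pd/C, EtOAc/MeOH, 20 °C
Reagents that add atoms: none
Why: Hydrogenolysis of the benzyl aryl ether over palladium on carbon at one atmosphere is faster than reduction of the chromone C2–C3 double bond, and neither the C3'–O bond of the lactone (not benzylic) nor the diarylmethane C9 is cleaved.

Compound list
1 | 1-(2,6-dihydroxy-4-methoxyphenyl)ethan-1-one (2',6'-dihydroxy-4'-methoxyacetophenone) | CC(=O)c1c(O)cc(OC)cc1O | starting material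
2 | 1-(2,6-dihydroxy-4-methoxyphenyl)butane-1,3-dione | CC(=O)CC(=O)c1c(O)cc(OC)cc1O | intermediate
3 | 5-hydroxy-7-methoxy-2-methyl-4H-chromen-4-one (eugenin) | Cc1cc(=O)c2c(O)cc(OC)cc2o1 | intermediate
4 | 7-methoxy-2-methyl-5-(prop-2-en-1-yloxy)-4H-chromen-4-one | Cc1cc(=O)c2c(OCC=C)cc(OC)cc2o1 | intermediate
5 | 5-hydroxy-7-methoxy-2-methyl-6-(prop-2-en-1-yl)-4H-chromen-4-one | Cc1cc(=O)c2c(O)c(CC=C)c(OC)cc2o1 | intermediate
6 | 5-(benzyloxy)-7-methoxy-2-methyl-6-(prop-2-en-1-yl)-4H-chromen-4-one | Cc1cc(=O)c2c(OCc3ccccc3)c(CC=C)c(OC)cc2o1 | intermediate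
7 | 5-(benzyloxy)-6-[3-(9-borabicyclo[3.3.1]nonan-9-yl)propyl]-7-methoxy-2-methyl-4H-chromen-4-one | Cc1cc(=O)c2c(OCc3ccccc3)c(CCCB3C4CCCC3CCC4)c(OC)cc2o1 | intermediate
8 | 5-(benzyloxy)-6-(3-hydroxypropyl)-7-methoxy-2-methyl-4H-chromen-4-one | Cc1cc(=O)c2c(OCc3ccccc3)c(CCCO)c(OC)cc2o1 | intermediate
9 | 3-[5-(benzyloxy)-7-methoxy-2-methyl-4-oxo-4H-chromen-6-yl]propanoic acid | Cc1cc(=O)c2c(OCc3ccccc3)c(CCC(=O)O)c(OC)cc2o1 | intermediate
10 | (2R)-pent-4-yn-2-ol | C#CC[C@@H](C)O | starting material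
11 | tert-butyldimethyl[(2R)-pent-4-yn-2-yloxy]silane | C#CC[C@@H](C)O[Si](C)(C)C(C)(C)C | intermediate
12 | tert-butyldimethyl{[(2R)-4-(tributylstannyl)pent-4-en-2-yl]oxy}silane | C=C(C[C@@H](C)O[Si](C)(C)C(C)(C)C)[Sn](CCCC)(CCCC)CCCC | intermediate
13 | 3-[5-(benzyloxy)-7-methoxy-2-methyl-4-oxo-4H-chromen-6-yl]propanoyl chloride | Cc1cc(=O)c2c(OCc3ccccc3)c(CCC(=O)Cl)c(OC)cc2o1 | intermediate
14 | 5-(benzyloxy)-6-[(6R)-6-(tert-butyldimethylsilyloxy)-4-methylidene-3-oxoheptyl]-7-methoxy-2-methyl-4H-chromen-4-one | C=C(C[C@@H](C)O[Si](C)(C)C(C)(C)C)C(=O)CCc1c(OCc2ccccc2)c2c(=O)cc(C)oc2cc1OC | intermediate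
15 | 5-(benzyloxy)-6-[(6R)-6-(tert-butyldimethylsilyloxy)-4-methylidene-3-oxo-2-(trifluoroacetyl)heptyl]-7-methoxy-2-methyl-4H-chromen-4-one (both epimers at the acylated carbon) | C=C(C[C@@H](C)O[Si](C)(C)C(C)(C)C)C(=O)C(C(=O)C(F)(F)F)Cc1c(OCc2ccccc2)c2c(=O)cc(C)oc2cc1OC | intermediate
16 | 5-(benzyloxy)-6-[(6R)-6-(tert-butyldimethylsilyloxy)-2-diazo-4-methylidene-3-oxoheptyl]-7-methoxy-2-methyl-4H-chromen-4-one | C=C(C[C@@H](C)O[Si](C)(C)C(C)(C)C)C(=O)C(=[N+]=[N-])Cc1c(OCc2ccccc2)c2c(=O)cc(C)oc2cc1OC | intermediate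
17 | prop-1-yn-1-yllithium | [Li]C#CC | starting material
18 | lithium prop-1-yn-1-olate | CC#C[O-].[Li+] | intermediate
19 | triisopropyl(prop-1-yn-1-yloxy)silane [1-(triisopropylsiloxy)propyne] | CC#CO[Si](C(C)C)(C(C)C)C(C)C | intermediate
20 | (5R)-2-{[5-(benzyloxy)-7-methoxy-2-methyl-4-oxo-4H-chromen-6-yl]methyl}-5-(tert-butyldimethylsilyloxy)-3-methylidenehex-1-en-1-one (vinylketene) | O=C=C(Cc1c(OCc2ccccc2)c2c(=O)cc(C)oc2cc1OC)C(=C)C[C@@H](C)O[Si](C)(C)C(C)(C)C | intermediate
21 | 4-{[5-(benzyloxy)-7-methoxy-2-methyl-4-oxo-4H-chromen-6-yl]methyl}-4-[(4R)-4-(tert-butyldimethylsilyloxy)pent-1-en-2-yl]-2-methyl-3-(triisopropylsilyloxy)cyclobut-2-en-1-one (both C4 epimers) | O=C1C(C)=C(O[Si](C(C)C)(C(C)C)C(C)C)C1(Cc1c(OCc2ccccc2)c2c(=O)cc(C)oc2cc1OC)C(=C)C[C@@H](C)O[Si](C)(C)C(C)(C)C | intermediate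
22 | (7R)-4-{[5-(benzyloxy)-7-methoxy-2-methyl-4-oxo-4H-chromen-6-yl]methyl}-7-(tert-butyldimethylsilyloxy)-2-methyl-5-methylidene-3-(triisopropylsilyloxy)octa-1,3-dien-1-one (dienylketene) | O=C=C(C)C(O[Si](C(C)C)(C(C)C)C(C)C)=C(Cc1c(OCc2ccccc2)c2c(=O)cc(C)oc2cc1OC)C(=C)C[C@@H](C)O[Si](C)(C)C(C)(C)C | intermediate
23 | 5-(benzyloxy)-6-({6-[(2R)-2-(tert-butyldimethylsilyloxy)propyl]-4-hydroxy-3-methyl-2-(triisopropylsilyloxy)phenyl}methyl)-7-methoxy-2-methyl-4H-chromen-4-one | COc1cc2oc(C)cc(=O)c2c(OCc3ccccc3)c1Cc1c(O[Si](C(C)C)(C(C)C)C(C)C)c(C)c(O)cc1C[C@@H](C)O[Si](C)(C)C(C)(C)C | intermediate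
24 | 3-{[5-(benzyloxy)-7-methoxy-2-methyl-4-oxo-4H-chromen-6-yl]methyl}-2-[(2R)-2-(tert-butyldimethylsilyloxy)propyl]-6-hydroxy-5-methyl-4-(triisopropylsilyloxy)benzaldehyde | COc1cc2oc(C)cc(=O)c2c(OCc3ccccc3)c1Cc1c(O[Si](C(C)C)(C(C)C)C(C)C)c(C)c(O)c(C=O)c1C[C@@H](C)O[Si](C)(C)C(C)(C)C | intermediate
25 | 3-{[5-(benzyloxy)-7-methoxy-2-methyl-4-oxo-4H-chromen-6-yl]methyl}-2-[(2R)-2-(tert-butyldimethylsilyloxy)propyl]-6-hydroxy-5-methyl-4-(triisopropylsilyloxy)benzoic acid | COc1cc2oc(C)cc(=O)c2c(OCc3ccccc3)c1Cc1c(O[Si](C(C)C)(C(C)C)C(C)C)c(C)c(O)c(C(=O)O)c1C[C@@H](C)O[Si](C)(C)C(C)(C)C | intermediate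
26 | 3-{[5-(benzyloxy)-7-methoxy-2-methyl-4-oxo-4H-chromen-6-yl]methyl}-4,6-dihydroxy-2-[(2R)-2-hydroxypropyl]-5-methylbenzoic acid | COc1cc2oc(C)cc(=O)c2c(OCc3ccccc3)c1Cc1c(O)c(C)c(O)c(C(=O)O)c1C[C@@H](C)O | intermediate
27 | (3R)-5-{[5-(benzyloxy)-7-methoxy-2-methyl-4-oxo-4H-chromen-6-yl]methyl}-6,8-dihydroxy-3,7-dimethyl-3,4-dihydro-1H-isochromen-1-one | COc1cc2oc(C)cc(=O)c2c(OCc3ccccc3)c1Cc1c(O)c(C)c(O)c2c1C[C@@H](C)OC2=O | intermediate
28 | (3R)-6,8-dihydroxy-5-[(5-hydroxy-7-methoxy-2-methyl-4-oxo-4H-chromen-6-yl)methyl]-3,7-dimethyl-3,4-dihydro-1H-isochromen-1-one (CNP0180307.1) | COc1cc2oc(C)cc(=O)c2c(O)c1Cc1c(O)c(C)c(O)c2c1C[C@@H](C)OC2=O | target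

Total step count: 16. Longest linear sequence: 13 steps (steps 1 to 6, 9, 10 and 12 to 16).

Steps most likely to fail

Step 12. After loss of N2, a 1,2-hydrogen shift from C9 to the electron-poor carbon can outrun the alkenyl shift, or the ketene can oligomerize or acylate the product phenol before the alkyne captures it. The fallback is a carbene-free thermal benzannulation in which the two ring C oxygens exchange their origins. It sets out from acid 9, alkyne 11 and siloxyalkyne 19 and comes back at lactone 27.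
- Acid 9 would be coupled with dimethylamine (Me2NH·HCl, EDC·HCl, HOBt, i-Pr2NEt, CH2Cl2) to 3-[5-(benzyloxy)-7-methoxy-2-methyl-4-oxo-4H-chromen-6-yl]-N,N-dimethylpropanamide F1.
- Tf2O and 2,4,6-collidine in ClCH2CH2Cl would convert F1 into its keteniminium ion; [2+2] cycloaddition with 11 and aqueous hydrolysis should give 4-{[5-(benzyloxy)-7-methoxy-2-methyl-4-oxo-4H-chromen-6-yl]methyl}-3-[(2R)-2-(tert-butyldimethylsilyloxy)propyl]cyclobut-2-en-1-one F2.
- Heating F2 with 19 in toluene at 80 to 110 °C (the thermal cyclobutenone form of the same benzannulation) should open F2 to a vinylketene whose carbonyl carbon becomes C6' and whose terminus becomes C5'. The result should be the isomeric phenol F3, with free 6'-OH, an 8'-O-triisopropylsilyl group and free C8a'.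
- Bu4NF would remove both silyl groups to give triol F4.
- MgCl2, Et3N and (CH2O)n would formylate the only free ring C position to give hydroxy aldehyde F5.
- NaClO2, NaH2PO4 and 2-methylbut-2-ene, followed by dilute HCl, would give hydroxy acid 26 and then lactone 27.

Step 9. Transmetalation of the hindered 1,1-disubstituted alkenylstannane may be slow, so that the acyl chloride is lost by debenzylative lactonization onto O5 and the stannane by protodestannylation. The fallback replaces acyl cross-coupling by carbonyl addition. It sets out from stannane 12 and alcohol 8 and comes back at enone 14.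
- Iododestannylation of 12 (I2, CH2Cl2, 0 °C) would give tert-butyl{[(2R)-4-iodopent-4-en-2-yl]oxy}dimethylsilane F6.
- Dess–Martin oxidation of 8 would give 3-[5-(benzyloxy)-7-methoxy-2-methyl-4-oxo-4H-chromen-6-yl]propanal F7.
- Nozaki–Hiyama–Kishi coupling (CrCl2, NiCl2 (cat.), DMF, 20 °C) would join F6 and F7 to allylic alcohol F8 (both carbinol epimers).
- Dess–Martin oxidation of F8 would give 14.

Step 13. Hydroxymethylation at the crowded C8a' position may stall, or the magnesium phenoxide may be alkylated on oxygen by formaldehyde on prolonged heating. The fallback is halogenation followed by carbonylative ring closure. It sets out from phenol 23 and comes back at lactone 27.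
- NBS (CH2Cl2, −78 °C) would brominate the only free position of ring C to give aryl bromide F9.
- Camphorsulfonic acid in MeOH would remove the secondary silyl ether to give bromo alcohol F10.
- Pd(OAc)2, Xantphos, CO (1 atm) and Et3N in toluene at 90 °C would close ring D by intramolecular alkoxycarbonylation to the 6'-O-triisopropylsilyl lactone F11.
- Bu4NF would then give 27.

Further compounds
F1 | step 12 | 3-[5-(benzyloxy)-7-methoxy-2-methyl-4-oxo-4H-chromen-6-yl]-N,N-dimethylpropanamide | CN(C)C(=O)CCc1c(OCc2ccccc2)c2c(=O)cc(C)oc2cc1OC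
F2 | step 12 | 4-{[5-(benzyloxy)-7-methoxy-2-methyl-4-oxo-4H-chromen-6-yl]methyl}-3-[(2R)-2-(tert-butyldimethylsilyloxy)propyl]cyclobut-2-en-1-one | O=C1C=C(C[C@@H](C)O[Si](C)(C)C(C)(C)C)C1Cc1c(OCc2ccccc2)c2c(=O)cc(C)oc2cc1OC
F3 | step 12 | 5-(benzyloxy)-6-({6-[(2R)-2-(tert-butyldimethylsilyloxy)propyl]-2-hydroxy-3-methyl-4-(triisopropylsilyloxy)phenyl}methyl)-7-methoxy-2-methyl-4H-chromen-4-one | COc1cc2oc(C)cc(=O)c2c(OCc3ccccc3)c1Cc1c(O)c(C)c(O[Si](C(C)C)(C(C)C)C(C)C)cc1C[C@@H](C)O[Si](C)(C)C(C)(C)C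
F4 | step 12 | 5-(benzyloxy)-6-({2,4-dihydroxy-6-[(2R)-2-hydroxypropyl]-3-methylphenyl}methyl)-7-methoxy-2-methyl-4H-chromen-4-one | COc1cc2oc(C)cc(=O)c2c(OCc3ccccc3)c1Cc1c(O)c(C)c(O)cc1C[C@@H](C)O
F5 | step 12 | 3-{[5-(benzyloxy)-7-methoxy-2-methyl-4-oxo-4H-chromen-6-yl]methyl}-4,6-dihydroxy-2-[(2R)-2-hydroxypropyl]-5-methylbenzaldehyde | COc1cc2oc(C)cc(=O)c2c(OCc3ccccc3)c1Cc1c(O)c(C)c(O)c(C=O)c1C[C@@H](C)O
F6 | step 9 | tert-butyl{[(2R)-4-iodopent-4-en-2-yl]oxy}dimethylsilane | C=C(I)C[C@@H](C)O[Si](C)(C)C(C)(C)C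
F7 | step 9 | 3-[5-(benzyloxy)-7-methoxy-2-methyl-4-oxo-4H-chromen-6-yl]propanal | Cc1cc(=O)c2c(OCc3ccccc3)c(CCC=O)c(OC)cc2o1
F8 | step 9 | 5-(benzyloxy)-6-[(6R)-6-(tert-butyldimethylsilyloxy)-3-hydroxy-4-methylideneheptyl]-7-methoxy-2-methyl-4H-chromen-4-one (both C3 epimers of the chain) | C=C(C[C@@H](C)O[Si](C)(C)C(C)(C)C)C(O)CCc1c(OCc2ccccc2)c2c(=O)cc(C)oc2cc1OC
F9 | step 13 | 5-(benzyloxy)-6-({5-bromo-6-[(2R)-2-(tert-butyldimethylsilyloxy)propyl]-4-hydroxy-3-methyl-2-(triisopropylsilyloxy)phenyl}methyl)-7-methoxy-2-methyl-4H-chromen-4-one | COc1cc2oc(C)cc(=O)c2c(OCc3ccccc3)c1Cc1c(O[Si](C(C)C)(C(C)C)C(C)C)c(C)c(O)c(Br)c1C[C@@H](C)O[Si](C)(C)C(C)(C)C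
F10 | step 13 | 5-(benzyloxy)-6-({5-bromo-4-hydroxy-6-[(2R)-2-hydroxypropyl]-3-methyl-2-(triisopropylsilyloxy)phenyl}methyl)-7-methoxy-2-methyl-4H-chromen-4-one | COc1cc2oc(C)cc(=O)c2c(OCc3ccccc3)c1Cc1c(O[Si](C(C)C)(C(C)C)C(C)C)c(C)c(O)c(Br)c1C[C@@H](C)O
F11 | step 13 | (3R)-5-{[5-(benzyloxy)-7-methoxy-2-methyl-4-oxo-4H-chromen-6-yl]methyl}-8-hydroxy-3,7-dimethyl-6-(triisopropylsilyloxy)-3,4-dihydro-1H-isochromen-1-one | COc1cc2oc(C)cc(=O)c2c(OCc3ccccc3)c1Cc1c(O[Si](C(C)C)(C(C)C)C(C)C)c(C)c(O)c2c1C[C@@H](C)OC2=O
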